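**Plan**

- Retrosynthesis: the end-game groups (C15 acid, C2 alcohol, C19 acetate) are taken back to a 2-silyloxy octalin ester. C3–C4 and C5–C10 are then cut together (intramolecular Diels–Alder), then C4=C5 (Z-olefination), then C9–C10 and C9–C8 (two boron-mediated alkenylations of one carbon).
- Feature that allows this: ring A carries its oxygen at C2 between the quaternary carbons C4 and C10 on either side of the C5–C10 fusion, and ring B keeps C7=C8. This is the pattern left by a C10=C1–C2(O)=C3 diene adding to a C4=C5 dienophile tethered through C6–C7=C8–C9.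
- Forward: (R)-citronellol gives C9 and C11–C15. C9 is borylated with the (E)-C10=C1 arm and then olefinated with the (Z)-C7=C8 arm. The chain is completed to the tetraene, heating closes ring A and ring B in one step, and five functional-group steps finish the target.
- Stereochemistry: C13 comes from (R)-citronellol. C9 comes from (+)-sparteine-mediated lithiation followed by two stereospecific 1,2-migrations. C4, C5 and C10 come from the cycloaddition (enoate geometry, trans-fused transition state, C9 control). C2 comes from a SmI2 reduction to the equatorial alcohol.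

Key step: step 14

Remark: labdane numbering (C1–C20) is used for all intermediates; (+)-sparteine is taken to give the (R)-α-lithiated benzoate, the mirror image of the (S)-species formed with (−)-sparteine.

**Route**

Step 1
Reactants: 1 (R)-citronellol
Product: 2 citronellol TBDPS ether
Conditions: TBDPSCl, imidazole, DMF, 23 °C
Reagents that add atoms: tert-butyl(chloro)diphenylsilane, CC(C)(C)[Si](Cl)(c1ccccc1)c1ccccc1
Why: Routine silyl ether formation on the primary alcohol (future C15–O); the TBDPS group is chosen because it should outlast the organolithium, aqueous-acid and oxidation steps and is removed only in step 17.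

Step 2
Reactants: 2 citronellol TBDPS ether
Product: 4 C9 alcohol, via aldehyde 3 (not isolated)
Conditions: O3, CH2Cl2/MeOH, −78 °C; then NaBH4, −78 → 23 °C
Reagents that add atoms: ozone, [O-][O+]=O
Why: Ozonolysis of the trisubstituted alkene with reductive (borohydride) work-up removes the isopropylidene group and leaves the primary alcohol whose carbon is C9, without touching the C13 stereocentre.

Step 3
Reactants: 4 C9 alcohol
Product: 5 TIB ester
Conditions: 2,4,6-triisopropylbenzoic acid, PPh3, DIAD, THF, 0 → 23 °C
Reagents that add atoms: 2,4,6-triisopropylbenzoic acid, CC(C)c1cc(C(C)C)c(C(=O)O)c(C(C)C)c1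
Why: Mitsunobu esterification installs the hindered benzoate that directs α-lithiation and later serves as the leaving group of the 1,2-migration without any Lewis acid.

Step 4
Reactants: 6 pent-3-yn-2-one
Product: 7 alkynyl dioxolane
Conditions: Me3SiOCH2CH2OSiMe3, TMSOTf (cat.), CH2Cl2, −78 °C
Reagents that add atoms: 1,2-bis(trimethylsilyloxy)ethane, C[Si](C)(C)OCCO[Si](C)(C)C
Why: Silyl-triflate-catalysed ketalisation with the bis-silyl ether of ethylene glycol masks the ynone carbonyl (future C2) at low temperature, where conjugate addition to the triple bond should not compete.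

Step 5
Reactants: 7 alkynyl dioxolane
Product: 8 alkenyl boronic ester
Conditions: pinacolborane, Cp2Zr(H)Cl (10 mol%), Et3N (10 mol%), 60 °C
Reagents that add atoms: pinacolborane, CC1(C)OBOC1(C)C
Why: Zirconium-catalysed hydroboration adds H and B syn across the alkyne and, for steric reasons, places boron on the methyl-bearing carbon (future C10) remote from the quaternary dioxolane carbon, so that boron ends trans to C2.

Step 6
Reactants: 9 pent-3-yn-1-ol
Product: 10 alkynyl TBS ether
Conditions: TBSCl, imidazole, DMF, 23 °C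
Reagents that add atoms: tert-butyl(chloro)dimethylsilane, CC(C)(C)[Si](C)(C)Cl
Why: Routine silylation; this primary TBS ether (future C5–O) is the silyl group that aqueous acid should remove in step 10 while the TBDPS ether stays.

Step 7
Reactants: 10 alkynyl TBS ether
Product: 12 (E)-vinyl iodide, via alkenylzirconocene 11 (not isolated)
Conditions: Cp2Zr(H)Cl (2 equiv), THF, 23 → 50 °C; then I2, 0 °C
Reagents that add atoms: iodine, II
Why: Hydrozirconation is a syn addition that, with excess reagent and gentle warming, equilibrates zirconium onto the less hindered methyl-bearing carbon (future C8), and iodinolysis with retention gives the (E)-iodide with iodine trans to the chain.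

Step 8
Reactants: 5 TIB ester; 8 alkenyl boronic ester
Product: 15 allylic boronic ester, via lithiated ester 13 (not isolated), via boronate complex 14 (not isolated)
Conditions: 5, s-BuLi, (+)-sparteine, Et2O, −78 °C; then 8, −78 °C; then 35 °C
Reagents that add atoms: none
Why: Lithiation–borylation: sparteine-controlled deprotonation gives the configurationally stable (R)-α-lithiated ester, boron is attached with retention, and the alkenyl group then migrates from boron to C9 with inversion at C9 and retention of the alkene geometry, which sets the C9 stereocentre and the (E)-C10=C1 arm.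

Step 9
Reactants: 12 (E)-vinyl iodide; 15 allylic boronic ester
Product: 19 bis-alkenyl compound, via alkenyllithium 16 (not isolated), via boronate complex 17 (not isolated), via iodo boronic ester 18 (not isolated)
Conditions: 12, t-BuLi, THF, −78 °C; then 15, −78 °C; then I2, THF, −78 °C; then NaOMe, MeOH, −78 → 23 °C
Reagents that add atoms: none
Why: Zweifel olefination: iodine activates the alkenyl group of the boronate, C9 migrates to C8 with retention, and anti elimination of boron and iodine inverts the alkenyl geometry, so the (E)-lithium reagent should deliver the (Z)-C7=C8 alkene (C9 cis to C6), with iodination expected at the open vinyl carbon C7 and not at the allyl terminus C1, which is neopentyl-like and inductively deactivated by the dioxolane.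

Step 10
Reactants: 19 bis-alkenyl compound
Product: 20 hydroxy enone
Conditions: 1 M HCl, THF, 23 °C
Reagents that add atoms: water, O
Why: Acid hydrolysis of the allylic (hence labile) dioxolane and of the primary TBS ether in one operation should free the (E)-enone and the C5 alcohol while the much more acid-stable TBDPS ether stays.

Step 11
Reactants: 20 hydroxy enone
Product: 21 keto aldehyde
Conditions: Dess–Martin periodinane, NaHCO3, CH2Cl2, 0 → 23 °C
Reagents that add atoms: none
Why: Buffered Dess–Martin oxidation takes the homoallylic alcohol to the β,γ-unsaturated aldehyde under near-neutral conditions that should not move C7=C8 into conjugation; the crude aldehyde is used at once.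

Step 12
Reactants: 21 keto aldehyde; 22 phosphonate
Product: 24 (Z)-enoate, via potassium phosphonate 23 (not isolated)
Conditions: 22, KN(SiMe3)2, 18-crown-6, THF, −78 °C; then 21, −78 °C
Reagents that add atoms: none
Why: Still–Gennari olefination: the dissociated potassium salt of the trifluoroethyl phosphonate adds to the aldehyde and eliminates under kinetic control to the (Z)-2-methyl enoate (ester cis to C6), and this weakly basic anion should neither enolise the aldehyde nor attack the hindered enone at −78 °C.

Step 13
Reactants: 24 (Z)-enoate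
Product: 25 tetraene
Conditions: TBSOTf, Et3N, CH2Cl2, −78 → 0 °C
Reagents that add atoms: tert-butyldimethylsilyl trifluoromethanesulfonate, CC(C)(C)[Si](C)(C)OS(=O)(=O)C(F)(F)F
Why: Soft enolisation (silyl triflate and amine) of the methyl ketone removes a proton from the C3 methyl group, the kinetic site of an enone, and gives the cross-conjugated 2-silyloxydiene under conditions that leave the ester untouched.

Step 14
Reactants: 25 tetraene
Product: 26 trans-octalin silyl enol ether
Conditions: PhMe (0.01 M), BHT, Et3N (trace), sealed tube, 150–170 °C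
Reagents that add atoms: none
Why: On heating, the s-cis 2-silyloxydiene C10=C1–C2(OTBS)=C3 adds across the tethered (Z)-enoate C4=C5 in a concerted suprafacial [4+2] cycloaddition; the closest known reaction type is the thermal type 1 intramolecular Diels–Alder reaction of 1,7,9-decatrienes carrying a 2-silyloxydiene. Ring A closes as the cycloaddition ring itself (six-membered, C10–C1=C2–C3–C4–C5, through the new C3–C4 and C5–C10 bonds), and ring B closes as the fused six-membered ring C5–C6–C7=C8–C9–C10 when the C5–C10 bond ties the four-atom tether back onto the diene terminus. C4 follows from the enoate geometry, because the ester stays cis to C6 and so ends axial, syn to C20 and anti to H5; C5 and C10 are set relative to each other by the trans-fused transition state, in which the ester is exo and the C18 methyl endo, the arrangement usual for 2-methylacrylate dienophiles. The absolute sense of C4, C5 and C10 is dictated by the C9 stereocentre, which is expected to keep its side chain pseudo-equatorial on the forming ring B and thereby select one diene face. The step thus needs trans-fusion on that face, secured by the (Z)-enoate, by the tether occupying the E position of C10 (C20 inside) and by C9. Because the tether and not the electronics makes C3 bond to C4, no Lewis acid is used, and the temperature is kept as low as the rate allows so that the cycloaddition stays faster than the 1,5-hydrogen shift that the inside C20 methyl makes possible.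

Step 15
Reactants: 26 trans-octalin silyl enol ether
Product: 27 C19 alcohol
Conditions: LiAlH4, Et2O, 0 → 23 °C
Reagents that add atoms: none
Why: Hydride reduction of the hindered axial ester gives the C19 primary alcohol, while the silyl enol ether (the masked C2 ketone) and the TBDPS ether are inert to LiAlH4.

Step 16
Reactants: 27 C19 alcohol
Product: 28 C19 acetate
Conditions: Ac2O, pyridine, DMAP, CH2Cl2, 23 °C
Reagents that add atoms: acetic anhydride, CC(=O)OC(C)=O
Why: Acylation of the only free hydroxyl; acetylating while C2 is still an enol ether and C15 a silyl ether avoids any later selection between hydroxyl groups.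

Step 17
Reactants: 28 C19 acetate
Product: 29 keto alcohol
Conditions: HF·pyridine, THF/pyridine, 0 → 23 °C
Reagents that add atoms: none
Why: Fluoride-mediated desilylation cleaves the silyl enol ether to the C2 ketone and the TBDPS ether to the C15 alcohol in one operation under conditions to which the acetate is stable.

Step 18
Reactants: 29 keto alcohol
Product: 30 diol acetate
Conditions: SmI2, H2O, Et3N, THF, 0 °C (short reaction time)
Reagents that add atoms: none
Why: Ketone reduction by SmI2 (single-electron transfer, dissolving-metal type) passes through a ketyl and an α-oxido organosamarium whose bulky metal-bound oxygen should settle equatorially, away from the syn-axial C19 and C20 groups, so that C2 is protonated from the axial side and the equatorial (2S) alcohol results, whereas hydride reagents entering from the open equatorial side would give the axial epimer.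

Step 19
Reactants: 30 diol acetate
Product: 32 target acid, via aldehyde 31 (not isolated)
Conditions: TEMPO (cat.), PhI(OAc)2, MeCN/H2O, 23 °C
Reagents that add atoms: water, O
Why: TEMPO/PhI(OAc)2 oxidation: the oxoammonium salt oxidises the primary C15 alcohol much faster than the secondary C2 alcohol and, in aqueous acetonitrile, should carry it through the aldehyde hydrate to the carboxylic acid while acetate, alkene and C2 hydroxyl remain.

**Compound list**

1 | (R)-citronellol, (3R)-3,7-dimethyloct-6-en-1-ol | CC(C)=CCC[C@@H](C)CCO | starting material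
2 | tert-butyl{[(3R)-3,7-dimethyloct-6-en-1-yl]oxy}diphenylsilane | CC(C)=CCC[C@@H](C)CCO[Si](c1ccccc1)(c1ccccc1)C(C)(C)C | intermediate
3 | (4R)-6-[(tert-butyldiphenylsilyl)oxy]-4-methylhexanal (not isolated) | O=CCC[C@@H](C)CCO[Si](c1ccccc1)(c1ccccc1)C(C)(C)C | intermediate
4 | (4R)-6-[(tert-butyldiphenylsilyl)oxy]-4-methylhexan-1-ol | OCCC[C@@H](C)CCO[Si](c1ccccc1)(c1ccccc1)C(C)(C)C | intermediate
5 | (4R)-6-[(tert-butyldiphenylsilyl)oxy]-4-methylhexyl 2,4,6-triisopropylbenzoate | CC(C)c1cc(C(C)C)c(C(=O)OCCC[C@@H](C)CCO[Si](c2ccccc2)(c2ccccc2)C(C)(C)C)c(C(C)C)c1 | intermediate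
6 | pent-3-yn-2-one | CC#CC(C)=O | starting material
7 | 2-methyl-2-(prop-1-yn-1-yl)-1,3-dioxolane | CC#CC1(C)OCCO1 | intermediate
8 | 4,4,5,5-tetramethyl-2-[(1Z)-1-(2-methyl-1,3-dioxolan-2-yl)prop-1-en-2-yl]-1,3,2-dioxaborolane (boron trans to the dioxolane carbon) | C/C(=C\C1(C)OCCO1)B1OC(C)(C)C(C)(C)O1 | intermediate
9 | pent-3-yn-1-ol | CC#CCCO | starting material
10 | tert-butyldimethyl(pent-3-yn-1-yloxy)silane | CC#CCCO[Si](C)(C)C(C)(C)C | intermediate
11 | [(2E)-5-[(tert-butyldimethylsilyl)oxy]pent-2-en-2-yl]chlorozirconocene (zirconium trans to the chain; not isolated) | C/C(=C\CCO[Si](C)(C)C(C)(C)C)[Zr](Cl)(C1C=CC=C1)C1C=CC=C1 | intermediate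
12 | tert-butyl{[(3E)-4-iodopent-3-en-1-yl]oxy}dimethylsilane | C/C(I)=C\CCO[Si](C)(C)C(C)(C)C | intermediate
13 | (1R,4R)-6-[(tert-butyldiphenylsilyl)oxy]-1-lithio-4-methylhexyl 2,4,6-triisopropylbenzoate, (+)-sparteine complex (not isolated) | [Li][C@@H](OC(=O)c1c(C(C)C)cc(C(C)C)cc1C(C)C)CC[C@@H](C)CCO[Si](c1ccccc1)(c1ccccc1)C(C)(C)C | intermediate
14 | lithium pinacol boronate complex formed from 13 and 8 (not isolated) | [Li+].CC1(C)O[B-](OC1(C)C)(/C(C)=C/C1(C)OCCO1)[C@@H](OC(=O)c1c(C(C)C)cc(C(C)C)cc1C(C)C)CC[C@@H](C)CCO[Si](c1ccccc1)(c1ccccc1)C(C)(C)C | intermediate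
15 | tert-butyl{[(3R,6S,7E)-3,7-dimethyl-8-(2-methyl-1,3-dioxolan-2-yl)-6-(4,4,5,5-tetramethyl-1,3,2-dioxaborolan-2-yl)oct-7-en-1-yl]oxy}diphenylsilane | CC1(C)OB(OC1(C)C)[C@@H](CC[C@@H](C)CCO[Si](c1ccccc1)(c1ccccc1)C(C)(C)C)/C(C)=C/C1(C)OCCO1 | intermediate
16 | [(2Z)-5-[(tert-butyldimethylsilyl)oxy]pent-2-en-2-yl]lithium (lithium trans to the chain; not isolated) | C/C([Li])=C\CCO[Si](C)(C)C(C)(C)C | intermediate
17 | lithium pinacol boronate complex formed from 15 and 16 (not isolated) | [Li+].CC1(C)O[B-](OC1(C)C)(/C(C)=C/CCO[Si](C)(C)C(C)(C)C)[C@@H](CC[C@@H](C)CCO[Si](c1ccccc1)(c1ccccc1)C(C)(C)C)/C(C)=C/C1(C)OCCO1 | intermediate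
18 | β-iodo boronic ester from iodination and 1,2-migration of 17 (one of the two face isomers is drawn, both eliminate to 19; not isolated) | CC1(OCCO1)/C=C(C)/[C@H](CC[C@@H](C)CCO[Si](c1ccccc1)(c1ccccc1)C(C)(C)C)[C@](C)(B1OC(C)(C)C(C)(C)O1)[C@@H](I)CCO[Si](C)(C)C(C)(C)C | intermediate
19 | tert-butyl{[(3R,6R,7E)-6-[(2Z)-5-[(tert-butyldimethylsilyl)oxy]pent-2-en-2-yl]-3,7-dimethyl-8-(2-methyl-1,3-dioxolan-2-yl)oct-7-en-1-yl]oxy}diphenylsilane | CC(C)(C)[Si](C)(C)OCC/C=C(C)\[C@@H](CC[C@@H](C)CCO[Si](c1ccccc1)(c1ccccc1)C(C)(C)C)/C(C)=C/C1(C)OCCO1 | intermediate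
20 | (3E,5R,8R)-10-[(tert-butyldiphenylsilyl)oxy]-5-[(2Z)-5-hydroxypent-2-en-2-yl]-4,8-dimethyldec-3-en-2-one | OCC/C=C(C)\[C@@H](CC[C@@H](C)CCO[Si](c1ccccc1)(c1ccccc1)C(C)(C)C)/C(C)=C/C(C)=O | intermediate
21 | (3Z,5R,6E)-5-[(3R)-5-[(tert-butyldiphenylsilyl)oxy]-3-methylpentyl]-4,6-dimethyl-8-oxonona-3,6-dienal | O=CC/C=C(C)\[C@@H](CC[C@@H](C)CCO[Si](c1ccccc1)(c1ccccc1)C(C)(C)C)/C(C)=C/C(C)=O | intermediate
22 | methyl 2-[bis(2,2,2-trifluoroethoxy)phosphoryl]propanoate | COC(=O)C(C)P(=O)(OCC(F)(F)F)OCC(F)(F)F | starting material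
23 | potassium salt of the carbanion of 22 (not isolated) | [K+].COC(=O)[C-](C)P(=O)(OCC(F)(F)F)OCC(F)(F)F | intermediate
24 | methyl (2Z,5Z,7R,8E)-7-[(3R)-5-[(tert-butyldiphenylsilyl)oxy]-3-methylpentyl]-2,6,8-trimethyl-10-oxoundeca-2,5,8-trienoate | COC(=O)/C(C)=C\C/C=C(C)\[C@@H](CC[C@@H](C)CCO[Si](c1ccccc1)(c1ccccc1)C(C)(C)C)/C(C)=C/C(C)=O | intermediate
25 | methyl (2Z,5Z,7R,8E)-10-[(tert-butyldimethylsilyl)oxy]-7-[(3R)-5-[(tert-butyldiphenylsilyl)oxy]-3-methylpentyl]-2,6,8-trimethylundeca-2,5,8,10-tetraenoate | COC(=O)/C(C)=C\C/C=C(C)\[C@@H](CC[C@@H](C)CCO[Si](c1ccccc1)(c1ccccc1)C(C)(C)C)/C(C)=C/C(O[Si](C)(C)C(C)(C)C)=C | intermediate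
26 | methyl (4R,5S,9R,10S,13R)-2-[(tert-butyldimethylsilyl)oxy]-15-[(tert-butyldiphenylsilyl)oxy]labda-1,7-dien-19-oate (trans-fused; ester axial, syn to the C10 methyl) | COC(=O)[C@]1(C)CC(O[Si](C)(C)C(C)(C)C)=C[C@@]2(C)[C@H](CC[C@@H](C)CCO[Si](c3ccccc3)(c3ccccc3)C(C)(C)C)C(C)=CC[C@H]12 | intermediate
27 | (4R,5S,9R,10S,13R)-2-[(tert-butyldimethylsilyl)oxy]-15-[(tert-butyldiphenylsilyl)oxy]labda-1,7-dien-19-ol | OC[C@]1(C)CC(O[Si](C)(C)C(C)(C)C)=C[C@@]2(C)[C@H](CC[C@@H](C)CCO[Si](c3ccccc3)(c3ccccc3)C(C)(C)C)C(C)=CC[C@H]12 | intermediate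
28 | (4R,5S,9R,10S,13R)-2-[(tert-butyldimethylsilyl)oxy]-15-[(tert-butyldiphenylsilyl)oxy]labda-1,7-dien-19-yl acetate | CC(=O)OC[C@]1(C)CC(O[Si](C)(C)C(C)(C)C)=C[C@@]2(C)[C@H](CC[C@@H](C)CCO[Si](c3ccccc3)(c3ccccc3)C(C)(C)C)C(C)=CC[C@H]12 | intermediate
29 | (4R,5S,9R,10S,13R)-15-hydroxy-2-oxolabd-7-en-19-yl acetate | CC(=O)OC[C@]1(C)CC(=O)C[C@@]2(C)[C@H](CC[C@@H](C)CCO)C(C)=CC[C@H]12 | intermediate
30 | (2S,4R,5S,9R,10S,13R)-2,15-dihydroxylabd-7-en-19-yl acetate | CC(=O)OC[C@]1(C)C[C@@H](O)C[C@@]2(C)[C@H](CC[C@@H](C)CCO)C(C)=CC[C@H]12 | intermediate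
31 | (2S,4R,5S,9R,10S,13R)-2-hydroxy-15-oxolabd-7-en-19-yl acetate (not isolated) | CC(=O)OC[C@]1(C)C[C@@H](O)C[C@@]2(C)[C@H](CC[C@@H](C)CC=O)C(C)=CC[C@H]12 | intermediate
32 | (2S,4R,5S,9R,10S,13R)-19-acetoxy-2-hydroxylabd-7-en-15-oic acid (CNP0162900.1) | CC(=O)OC[C@]1(C)C[C@@H](O)C[C@@]2(C)[C@H](CC[C@@H](C)CC(=O)O)C(C)=CC[C@H]12 | target

**Count**

Total steps: 19. Longest linear sequence: 15 steps (steps 1–3 and 8–19, from 1 to 32).

**Steps most likely to fail**

1. Step 14 (cycloaddition). What may go wrong:
   - the cycloaddition may need a temperature at which the 1,5-hydrogen shift from C20 into the diene, or loss of the silyl group, overtakes it;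
   - the ester-exo preference and the steering by C9 may be too weak, so that cis-fusion or addition to the other diene face competes.

2. Step 9 (Zweifel olefination on an allylic boronic ester). What may go wrong: iodine may attack the allyl terminus of boronate 17 (allylic transposition with loss of the C9–B group) instead of the alkenyl group, or the allylic boron may shift along the allyl unit and erode C9.

   Fallback (boron kept non-allylic, the C10=C1 double bond introduced afterwards), setting out from 8 and returning at 20: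
   - Hydrogenation of 8 (H2, Pd/C) gives the saturated secondary boronic ester F1, racemic at C10, a centre that is erased later.
   - Lithiation–borylation of 5 with F1 under the conditions of step 8 gives the secondary alkyl boronic ester F2.
   - Zweifel olefination of F2 with alkenyllithium 16 is then the ordinary secondary-alkyl case and gives the mono-alkene F3.
   - 1 M HCl removes dioxolane and TBS ether to give the saturated hydroxy ketone F4.
   - TMSOTf/Et3N under equilibrating conditions gives the bis-silylated enol ether F5.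
   - Saegusa–Ito oxidation of F5 with Pd(OAc)2, followed by mild acidic work-up, introduces C10=C1 (the only side on which this methyl ketone can be desaturated) and gives hydroxy enone 20.

3. Step 18 (SmI2 reduction). What may go wrong: protonation of the reduced C2 centre may not be cleanly axial, leaving the axial alcohol as a co-product, or the acetate may be partly cleaved under the aqueous amine conditions.

   Fallback (internal hydride delivery before the acetate is in place), setting out from 27 and returning at 30:
   - AcOH/THF/H2O cleaves only the silyl enol ether of 27 and gives the keto alcohol F6.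
   - Me4NBH(OAc)3 in MeCN/AcOH (hydroxyl-directed reduction) is bound by the axial C19 hydroxyl and should deliver hydride intramolecularly to the axial face of C2, giving the equatorial alcohol in the diol F7.
   - AcCl with 2,4,6-collidine at −78 °C acetylates the primary C19 hydroxyl to give the mono-acetate F8.
   - HF·pyridine removes the TBDPS group of F8 and gives 30.

**Further compounds**

F1 | step 9 | 4,4,5,5-tetramethyl-2-[1-(2-methyl-1,3-dioxolan-2-yl)propan-2-yl]-1,3,2-dioxaborolane (racemic) | CC(CC1(C)OCCO1)B1OC(C)(C)C(C)(C)O1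
F2 | step 9 | C10-saturated analogue of 15 (C9 as in 15, C10 epimers) | CC1(C)OB(OC1(C)C)[C@@H](CC[C@@H](C)CCO[Si](c1ccccc1)(c1ccccc1)C(C)(C)C)C(C)CC1(C)OCCO1
F3 | step 9 | C10,C1-dihydro analogue of 19 (C9 as in 19, C10 epimers) | CC(C)(C)[Si](C)(C)OCC/C=C(C)\[C@@H](CC[C@@H](C)CCO[Si](c1ccccc1)(c1ccccc1)C(C)(C)C)C(C)CC1(C)OCCO1
F4 | step 9 | C10,C1-dihydro analogue of 20, saturated hydroxy methyl ketone (C10 epimers) | OCC/C=C(C)\[C@@H](CC[C@@H](C)CCO[Si](c1ccccc1)(c1ccccc1)C(C)(C)C)C(C)CC(C)=O
F5 | step 9 | trimethylsilyl enol ether (C1=C2) and C5 trimethylsilyl ether of F4 | C[Si](C)(C)OCC/C=C(C)\[C@@H](CC[C@@H](C)CCO[Si](c1ccccc1)(c1ccccc1)C(C)(C)C)C(C)C=C(C)O[Si](C)(C)C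
F6 | step 18 | (4R,5S,9R,10S,13R)-15-[(tert-butyldiphenylsilyl)oxy]-19-hydroxylabd-7-en-2-one | OC[C@]1(C)CC(=O)C[C@@]2(C)[C@H](CC[C@@H](C)CCO[Si](c3ccccc3)(c3ccccc3)C(C)(C)C)C(C)=CC[C@H]12
F7 | step 18 | (2S,4R,5S,9R,10S,13R)-15-[(tert-butyldiphenylsilyl)oxy]labd-7-ene-2,19-diol | OC[C@]1(C)C[C@@H](O)C[C@@]2(C)[C@H](CC[C@@H](C)CCO[Si](c3ccccc3)(c3ccccc3)C(C)(C)C)C(C)=CC[C@H]12
F8 | step 18 | (2S,4R,5S,9R,10S,13R)-15-[(tert-butyldiphenylsilyl)oxy]-2-hydroxylabd-7-en-19-yl acetate | CC(=O)OC[C@]1(C)C[C@@H](O)C[C@@]2(C)[C@H](CC[C@@H](C)CCO[Si](c3ccccc3)(c3ccccc3)C(C)(C)C)C(C)=CC[C@H]12
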